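The runs are simulated for an exercise; noise was put on by code.

**The choice.** The reckoning here follows one concentration for the order of the rate, and the choice is dissolved gas. The measure carried is the conversion time constant: the time in which the fraction of the charge not turned into target falls by a factor e.

the same everywhere: gas phase 7.6 mM (held)

| run | substrate | remark | time |
|---|---|---|---|
| green | 24 mM | run made earlier |  |
| teal | 98 mM | run made earlier |  |
| flask | 49 mM |  | 10 min |

| run | time / min | target / % | substrate / % |
|---|---|---|---|
| green | 0.500 | 1.4 | 100.1 |
| green | 0.833 | 1.4 | 97.5 |
| green | 1.50 | 5.6 | 94.4 |
| green | 3.00 | 11.8 | 88.9 |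
| green | 6.00 | 25.3 | 72.9 |
| teal | 0.500 | 1.7 | 100.3 |
| teal | 1.50 | 5.1 | 96.0 |
| teal | 3.00 | 8.3 | 92.7 |
| teal | 4.00 | 11.4 | 88.1 |
| teal | 6.00 | 17.0 | 82.1 |

(standard deviation of a reading: 1 percentage point)

- at the start none of the gas phase is in solution

* amount of target in percent of the substrate charged, at 2.0 min, 5.0 min and 10 min

**Two extremes.** If uptake is fast, dissolved gas stays at saturation and the reaction is pseudo-first-order, so the time constant is the same at every charge. If uptake is the rate-limiting step, a fixed amount reacts per minute, so the time constant grows in proportion to the charge. Going from green to teal, that proportion is 4.08.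

**The runs.** The last readings give 20.6 min for green and 32.2 min for teal. Their ratio, as read, of 1.56 is above the first extreme's ratio of 1 and less than the second's, so these readings place the runs between the extremes. Taken as two resistances in series, uptake and reaction give a time constant that is a straight line in the charge. My reckoning on that line gives the flask a conversion time constant of 24.5 min. That means 7.84%, 18.5% and 33.5% of target. The first figure may run high: the flask starts with no dissolved gas, and the green reading of 1.4% at 0.833 min stands below the 3.96% that green's own time constant gives.

**The forecast.** It says 7%, 16.5% and 31%, on the ground that “The order in substrate is therefore about 0.75”. At 10 min it stands below my figure.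

**The result.** The flask gives 6.24%, 17.8% and 31.9%, and the forecast held.

    gas phase ⇌ dissolved gas, rate k1*(csat - [dissolved gas]) (kL = 0.0120 s⁻¹)
    substrate + dissolved gas ⇌ target (K = 290 L mol⁻¹, k = 0.220 L mol⁻¹ s⁻¹)
    dissolved gas + target → over-reacted product (k = 0.0480 L mol⁻¹ s⁻¹)
    dissolved gas → decomposed reagent (k = 0.00180 s⁻¹)

**What stood.** The target of the flask at 10 min corresponds to a time constant of 26.0 min, longer than the 24.5 min reckoned, with dissolved gas at 61.6% of saturation. In the flask at that time, the half-life of target by the path to over-reacted product is 51 min, long against the 10 min of the run, and over-reacted product stands at 2.09%.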